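**Retrosynthetic overview**

1. Target 19 is a bicyclo[3.3.1]nonane-2,4,9-trione. The C7 prenyl group is traced back to an exocyclic C7=CH2 (hydroboration from the exo face, then B-alkyl Suzuki–Miyaura coupling) and the catechol to its diphenylmethylene ketal.
2. Ring B is opened at C5–C6. This bond is made last, by dehydrative allylic alkylation with zerovalent palladium inside a monocyclic, dearomatised acylphloroglucinol (ring A) that carries C8–C7(=CH2)–CH2OH on C1. The enabling feature is ring A (C1–C2–C3–C4–C5–C9), a vinylogous acid: C5 is a soft carbon nucleophile, its enol OH is acidic enough to ionise the allylic alcohol, and the C6–C7(=CH2) unit is a symmetric 2-substituted π-allyl.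
3. The C1–C8 bond between two quaternary carbons comes from a dearomative Claisen rearrangement of the para aryl ether. The C9–O–CH2 ether is a temporary tether cleaved in the same event; the (Z)-tetrasubstituted alkene and a chair transition state set C8 relative to C1, and a chiral divalent copper Lewis acid sets the absolute sense.
4. Building blocks: maclurin (ring A and the aroyl group), prenyl bromide, and a (Z)-hydroxy ester from syn-carbomagnesiation of but-2-yn-1-ol.
5. Ring order: aromatic ring A (maclurin), dearomatised ring A (step 5), ring B (step 7); C7 is set last (step 8).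

Key step: step 7

Assumptions: maclurin (1) is bought; β-triketones are drawn as one enol tautomer, with locants C1–C9 those of the core of 19; the ligand's sense of induction in step 5 is to be established on the first run.

**Route**

Step 1
Reactants: 1 maclurin; 2 dichlorodiphenylmethane
Product: 3 (2,2-diphenyl-1,3-benzodioxol-5-yl)(2,4,6-trihydroxyphenyl)methanone
Conditions: 2 (1.3 equiv), Ph2O, 175 °C
Reagents that add atoms: none
Why: Catechol ketalisation with a gem-dichloride is selective because only the 1,2-diol can close the five-membered 1,3-benzodioxole, so the three phloroglucinol hydroxyls stay free.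

Step 2
Reactants: 3 catechol ketal; 4 prenyl bromide
Product: 5 (2,2-diphenyl-1,3-benzodioxol-5-yl)[2,4,6-trihydroxy-3,5-bis(3-methylbut-2-en-1-yl)phenyl]methanone
Conditions: 4 (2.2 equiv), KOH (aq), 0 °C
Reagents that add atoms: none
Why: Aqueous C-prenylation of an acylphloroglucinol polyanion: hydrogen bonding of water to the phenoxide oxygens steers the soft allylic bromide to the two ring CH carbons.

Step 3
Reactants: 6 but-2-yn-1-ol; 7 5-bromo-2-methylpent-2-ene
Product: 11 methyl (2Z)-2-(hydroxymethyl)-3,7-dimethylocta-2,6-dienoate, via 4-methylpent-3-enylmagnesium bromide 8 (not isolated), via alkenylmagnesium alkoxide 9 (not isolated), via hydroxy acid 10 (not isolated)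
Conditions: 7, Mg, THF; then 6, Fe(acac)3 (10 mol%), THF, −78 to 0 °C; CO2, −78 °C to rt; 1 M HCl; TMSCHN2, MeOH–PhMe, 0 °C
Reagents that add atoms: carbon dioxide O=C=O; (trimethylsilyl)diazomethane C[Si](C)(C)C=[N+]=[N-]
Why: Alkoxide-directed, iron-catalysed syn-carbomagnesiation of the propargylic alcohol puts the new alkyl group on the distal alkyne carbon and magnesium on the proximal one, cis to each other, so carboxylation with retention and O-methylation give the tetrasubstituted alkene with the ester cis to the homoprenyl group and CH2OH cis to methyl (carbometalation with electrophile trapping).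

Step 4
Reactants: 5 diprenylated ketal; 11 (Z)-hydroxy ester
Product: 12 methyl (2Z)-2-{[4-(2,2-diphenyl-1,3-benzodioxole-5-carbonyl)-3,5-dihydroxy-2,6-bis(3-methylbut-2-en-1-yl)phenoxy]methyl}-3,7-dimethylocta-2,6-dienoate
Conditions: PPh3, DIAD, THF, 0 °C to rt
Reagents that add atoms: none
Why: Mitsunobu etherification: the oxyphosphonium salt of the primary allylic alcohol is displaced (SN2; SN2′ is blocked by the fully substituted alkene terminus) by the most acidic phenol, the one para to the aroyl group, while the two ortho hydroxyls stay chelated to the ketone.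

Step 5
Reactants: 12 aryl allyl ether
Product: 13 methyl (3S)-3-[(1R)-3-(2,2-diphenyl-1,3-benzodioxole-5-carbonyl)-2,4-dihydroxy-1,5-bis(3-methylbut-2-en-1-yl)-6-oxocyclohexa-2,4-dien-1-yl]-3,7-dimethyl-2-methylideneoct-6-enoate
Conditions: [Cu(tBu-box)(H2O)2](SbF6)2 (10 mol%, whichever antipode gives 13), CH2Cl2, rt
Reagents that add atoms: none
Why: Proposed new method: two-point binding of the ester carbonyl and the ether oxygen of the 2-(aryloxymethyl)enoate to the chiral divalent copper Lewis acid should weaken the O–CH2 bond and lower the enoate LUMO, so that the arene carbon C1 adds to the Re face of C8 through a chair six-membered transition state (a charge-accelerated dearomative Claisen rearrangement, formally conjugate addition then retro-oxa-Michael cleavage of the ether tether); the (Z)-alkene with methyl pseudo-axial fixes C8 relative to C1 and the ligand fixes the absolute sense; the closest known reaction types are the copper–bis(oxazoline)-catalysed enantioselective Gosteli–Claisen rearrangement of 2-alkoxycarbonyl allyl vinyl ethers and the Lewis-acid-catalysed dearomative Claisen rearrangement of allyl aryl ethers bearing a chelating carbonyl group.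

Step 6
Reactants: 13 α-methylidene ester
Product: 14 (6R)-4-(2,2-diphenyl-1,3-benzodioxole-5-carbonyl)-3,5-dihydroxy-6-[(3R)-1-hydroxy-3,7-dimethyl-2-methylideneoct-6-en-3-yl]-2,6-bis(3-methylbut-2-en-1-yl)cyclohexa-2,4-dien-1-one
Conditions: i-Bu2AlH (6 equiv), CH2Cl2, −78 to −40 °C; aq. KNaC4H4O6
Reagents that add atoms: none
Why: 1,2-Reduction of the conjugated ester to the allylic alcohol, the ring-A trione being masked in the flask as its unreactive aluminium dienolate after deprotonation of the two enol hydroxyls (ester reduction).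

Step 7
Reactants: 14 allylic alcohol
Product: 15 (1S,5S,8R)-3-(2,2-diphenyl-1,3-benzodioxole-5-carbonyl)-4-hydroxy-8-methyl-7-methylidene-1,5-bis(3-methylbut-2-en-1-yl)-8-(4-methylpent-3-en-1-yl)bicyclo[3.3.1]non-3-ene-2,9-dione
Conditions: Pd(PPh3)4 (5 mol%), PhMe, 4 Å MS, 60 °C
Reagents that add atoms: none
Why: The acidic enol of ring A activates the allylic hydroxyl so that zerovalent palladium ionises the C–O bond to a cationic 2-substituted π-allyl complex with two CH2 termini (water is the only leaving group), and the ring-A enolate then attacks one terminus through C5, anti to palladium, to forge C5–C6. The closest known reaction type is the Tsuji–Trost allylation of acidic 1,3-dicarbonyl pronucleophiles with free allylic alcohols, and in particular the palladium-catalysed allylic annulation of acylphloroglucinols with 2-methylidenepropane-1,3-diyl electrophiles to 7-methylidenebicyclo[3.3.1]nonanes. Ring B (C1, C8, C7, C6, C5, C9) closes in a 6-exo mode with respect to the allyl unit, the surviving alkene ending exocyclic at C7, and because the π-allyl is symmetric either terminus gives the same product. The only new stereocentre, C5, is dictated by C1: the three-carbon tether on C1 can reach C5 only on the face of ring A that carries C8, so the C9 bridge must be cis. The step needs C-alkylation at C5 rather than at oxygen or at the aroyl-bearing C3, and C–O rather than C1–C8 ionisation; O-allyl enol ethers re-ionise under zerovalent palladium and funnel to the C5 product, which alone keeps the enolised β-triketone, C3 is the most hindered site, and the moderate temperature and protonated hydroxyl leaving group favour C–O ionisation.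

Step 8
Reactants: 15 7-methylidene bicycle; 16 1-bromo-2-methylprop-1-ene
Product: 18 (1S,5S,7S,8R)-3-(2,2-diphenyl-1,3-benzodioxole-5-carbonyl)-4-hydroxy-8-methyl-1,5,7-tris(3-methylbut-2-en-1-yl)-8-(4-methylpent-3-en-1-yl)bicyclo[3.3.1]non-3-ene-2,9-dione, via B-alkyl-9-borabicyclo[3.3.1]nonane 17 (not isolated)
Conditions: 9-BBN-H (3 equiv), THF, 0 °C to rt; then 16, PdCl2(dppf) (5 mol%), K3PO4 (aq), DMF, 50 °C
Reagents that add atoms: none
Why: Hydroboration then B-alkyl Suzuki–Miyaura coupling: the hindered borane adds to the only 1,1-disubstituted alkene, boron at the terminal carbon and hydrogen to C7 from the exo face (the endo face is screened by ring A), so the new CH2 group, and after sp3–sp2 coupling the prenyl group, sits endo at C7, cis to the C8 methyl as in 19.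

Step 9
Reactants: 18 protected target
Product: 19 (1S,5S,7S,8R)-3-(3,4-dihydroxybenzoyl)-4-hydroxy-8-methyl-1,5,7-tris(3-methylbut-2-en-1-yl)-8-(4-methylpent-3-en-1-yl)bicyclo[3.3.1]non-3-ene-2,9-dione
Conditions: AcOH–H2O (4:1), 90 °C
Reagents that add atoms: none
Why: Acid-catalysed ketal hydrolysis through the doubly benzylic, oxygen-stabilised cation in a weak acid that should not protonate the trisubstituted alkenes, so the enol and prenyl groups are not cyclised.

**Compound list**

1 | maclurin, (3,4-dihydroxyphenyl)(2,4,6-trihydroxyphenyl)methanone | Oc1cc(O)c(C(=O)c2ccc(O)c(O)c2)c(O)c1 | starting material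
2 | dichlorodiphenylmethane | ClC(Cl)(c1ccccc1)c1ccccc1 | starting material
3 | (2,2-diphenyl-1,3-benzodioxol-5-yl)(2,4,6-trihydroxyphenyl)methanone | Oc1cc(O)c(C(=O)c2ccc3OC(c4ccccc4)(c4ccccc4)Oc3c2)c(O)c1 | intermediate
4 | prenyl bromide, 1-bromo-3-methylbut-2-ene | CC(C)=CCBr | starting material
5 | (2,2-diphenyl-1,3-benzodioxol-5-yl)[2,4,6-trihydroxy-3,5-bis(3-methylbut-2-en-1-yl)phenyl]methanone | Oc1c(CC=C(C)C)c(O)c(C(=O)c2ccc3OC(c4ccccc4)(c4ccccc4)Oc3c2)c(O)c1CC=C(C)C | intermediate
6 | but-2-yn-1-ol | CC#CCO | starting material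
7 | 5-bromo-2-methylpent-2-ene | CC(C)=CCCBr | starting material
8 | 4-methylpent-3-enylmagnesium bromide | CC(C)=CCC[Mg]Br | intermediate
9 | bromo[(1Z)-1-{[(bromomagnesio)oxy]methyl}-2,6-dimethylhepta-1,5-dien-1-yl]magnesium (Mg cis to the homoprenyl group) | Br[Mg]/C(CO[Mg]Br)=C(/C)CCC=C(C)C | intermediate
10 | (2Z)-2-(hydroxymethyl)-3,7-dimethylocta-2,6-dienoic acid | OC(=O)/C(CO)=C(/C)CCC=C(C)C | intermediate
11 | methyl (2Z)-2-(hydroxymethyl)-3,7-dimethylocta-2,6-dienoate | COC(=O)/C(CO)=C(/C)CCC=C(C)C | intermediate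
12 | methyl (2Z)-2-{[4-(2,2-diphenyl-1,3-benzodioxole-5-carbonyl)-3,5-dihydroxy-2,6-bis(3-methylbut-2-en-1-yl)phenoxy]methyl}-3,7-dimethylocta-2,6-dienoate | COC(=O)/C(COc1c(CC=C(C)C)c(O)c(C(=O)c2ccc3OC(c4ccccc4)(c4ccccc4)Oc3c2)c(O)c1CC=C(C)C)=C(/C)CCC=C(C)C | intermediate
13 | methyl (3S)-3-[(1R)-3-(2,2-diphenyl-1,3-benzodioxole-5-carbonyl)-2,4-dihydroxy-1,5-bis(3-methylbut-2-en-1-yl)-6-oxocyclohexa-2,4-dien-1-yl]-3,7-dimethyl-2-methylideneoct-6-enoate | CC(C)=CCC[C@](C)(C(=C)C(=O)OC)[C@@]1(CC=C(C)C)C(=O)C(CC=C(C)C)=C(O)C(C(=O)c2ccc3OC(c4ccccc4)(c4ccccc4)Oc3c2)=C1O | intermediate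
14 | (6R)-4-(2,2-diphenyl-1,3-benzodioxole-5-carbonyl)-3,5-dihydroxy-6-[(3R)-1-hydroxy-3,7-dimethyl-2-methylideneoct-6-en-3-yl]-2,6-bis(3-methylbut-2-en-1-yl)cyclohexa-2,4-dien-1-one | CC(C)=CCC[C@](C)(C(=C)CO)[C@@]1(CC=C(C)C)C(=O)C(CC=C(C)C)=C(O)C(C(=O)c2ccc3OC(c4ccccc4)(c4ccccc4)Oc3c2)=C1O | intermediate
15 | (1S,5S,8R)-3-(2,2-diphenyl-1,3-benzodioxole-5-carbonyl)-4-hydroxy-8-methyl-7-methylidene-1,5-bis(3-methylbut-2-en-1-yl)-8-(4-methylpent-3-en-1-yl)bicyclo[3.3.1]non-3-ene-2,9-dione | CC(C)=CCC[C@]1(C)C(=C)C[C@]2(CC=C(C)C)C(=O)[C@@]1(CC=C(C)C)C(=O)C(C(=O)c1ccc3OC(c4ccccc4)(c4ccccc4)Oc3c1)=C2O | intermediate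
16 | 1-bromo-2-methylprop-1-ene | CC(C)=CBr | starting material
17 | (1S,5S,7S,8R)-7-[(9-borabicyclo[3.3.1]nonan-9-yl)methyl] analogue of 15 (CH2B endo at C7; enol drawn free) | CC(C)=CCC[C@]1(C)[C@@H](CB3C4CCCC3CCC4)C[C@]2(CC=C(C)C)C(=O)[C@@]1(CC=C(C)C)C(=O)C(C(=O)c1ccc3OC(c4ccccc4)(c4ccccc4)Oc3c1)=C2O | intermediate
18 | (1S,5S,7S,8R)-3-(2,2-diphenyl-1,3-benzodioxole-5-carbonyl)-4-hydroxy-8-methyl-1,5,7-tris(3-methylbut-2-en-1-yl)-8-(4-methylpent-3-en-1-yl)bicyclo[3.3.1]non-3-ene-2,9-dione | CC(C)=CCC[C@]1(C)[C@@H](CC=C(C)C)C[C@]2(CC=C(C)C)C(=O)[C@@]1(CC=C(C)C)C(=O)C(C(=O)c1ccc3OC(c4ccccc4)(c4ccccc4)Oc3c1)=C2O | intermediate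
19 | (1S,5S,7S,8R)-3-(3,4-dihydroxybenzoyl)-4-hydroxy-8-methyl-1,5,7-tris(3-methylbut-2-en-1-yl)-8-(4-methylpent-3-en-1-yl)bicyclo[3.3.1]non-3-ene-2,9-dione | CC(C)=CCC[C@]1(C)[C@@H](CC=C(C)C)C[C@]2(CC=C(C)C)C(=O)[C@@]1(CC=C(C)C)C(=O)C(C(=O)c1ccc(O)c(O)c1)=C2O | target

**Step count and risks**

Total: 9 steps. Longest linear sequence: 8 steps (1, 2, 4, 5, 6, 7, 8, 9 from maclurin).

Step 5 (proposed method). The hindered, weakly basic aryl-ether oxygen may fail to chelate copper while the free chelating phenols compete for the metal. The rearrangement may then need heat and run without facial control, or the Lewis acid may promote premature attack of C5 on the enoate. The fallback uses known chemistry and replaces catalysis by resolution. It sets out from 12: an uncatalysed dearomative Claisen rearrangement in PhMe at 100 °C should give 13 as the racemate, that is together with its mirror image ent-13 F1. Reduction with i-Bu2AlH as in step 6 gives 14 together with ent-14 F2, and the palladium closure as in step 7 gives 15 together with ent-15 F3. Preparative HPLC on amylose tris(3,5-dimethylphenylcarbamate) removes F3, and the route is rejoined at 15.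

Step 8. The borane may also add to the four trisubstituted alkenes or be consumed by the enol, and transmetalation of the β-branched alkylborane may be slow enough for protodeboronation to compete. The fallback sets out from 15 and builds the prenyl group by hydroformylation and olefination instead. Rhodium-catalysed hydroformylation (Rh(acac)(CO)2, tris(2,4-di-tert-butylphenyl) phosphite, CO/H2, PhMe, 60 °C) can only give the linear aldehyde from a 1,1-disubstituted alkene and should add hydrogen to C7 from the exo face, giving the C7-endo 2-oxoethyl aldehyde F4. Wittig olefination with excess Ph3P=C(CH3)2 (from isopropyltriphenylphosphonium iodide and n-BuLi) rejoins the route at 18.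

Step 3. The alkyl organomagnesium reagent may transfer a β-hydride (reduction instead of carbometalation), add with the other regiochemistry, or the alkenylmagnesium may lose its geometry before carboxylation. The fallback sets out from 7 and uses carbocupration instead. Alkylation of LiC≡CH·H2NCH2CH2NH2 in DMSO gives 6-methylhept-5-en-1-yne F5, and n-BuLi then ClCO2Me gives methyl 7-methyloct-6-en-2-ynoate F6. Syn-addition of Me2CuLi at −78 °C followed by iodination of the alkenylcopper gives methyl (2E)-2-iodo-3,7-dimethylocta-2,6-dienoate F7, with iodine cis to the new methyl. Stille coupling with Bu3SnCH2OH (Pd(PPh3)4, dioxane, 90 °C) rejoins the route at 11.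

Further compounds
F1 | step 5 | ent-13, methyl (3R)-3-[(1S)-3-(2,2-diphenyl-1,3-benzodioxole-5-carbonyl)-2,4-dihydroxy-1,5-bis(3-methylbut-2-en-1-yl)-6-oxocyclohexa-2,4-dien-1-yl]-3,7-dimethyl-2-methylideneoct-6-enoate | CC(C)=CCC[C@@](C)(C(=C)C(=O)OC)[C@]1(CC=C(C)C)C(=O)C(CC=C(C)C)=C(O)C(C(=O)c2ccc3OC(c4ccccc4)(c4ccccc4)Oc3c2)=C1O
F2 | step 5 | ent-14, (6S)-4-(2,2-diphenyl-1,3-benzodioxole-5-carbonyl)-3,5-dihydroxy-6-[(3S)-1-hydroxy-3,7-dimethyl-2-methylideneoct-6-en-3-yl]-2,6-bis(3-methylbut-2-en-1-yl)cyclohexa-2,4-dien-1-one | CC(C)=CCC[C@@](C)(C(=C)CO)[C@]1(CC=C(C)C)C(=O)C(CC=C(C)C)=C(O)C(C(=O)c2ccc3OC(c4ccccc4)(c4ccccc4)Oc3c2)=C1O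
F3 | step 5 | ent-15, (1R,5R,8S)-3-(2,2-diphenyl-1,3-benzodioxole-5-carbonyl)-4-hydroxy-8-methyl-7-methylidene-1,5-bis(3-methylbut-2-en-1-yl)-8-(4-methylpent-3-en-1-yl)bicyclo[3.3.1]non-3-ene-2,9-dione | CC(C)=CCC[C@@]1(C)C(=C)C[C@@]2(CC=C(C)C)C(=O)[C@]1(CC=C(C)C)C(=O)C(C(=O)c1ccc3OC(c4ccccc4)(c4ccccc4)Oc3c1)=C2O
F4 | step 8 | (1S,5S,7R,8R)-3-(2,2-diphenyl-1,3-benzodioxole-5-carbonyl)-4-hydroxy-8-methyl-1,5-bis(3-methylbut-2-en-1-yl)-8-(4-methylpent-3-en-1-yl)-7-(2-oxoethyl)bicyclo[3.3.1]non-3-ene-2,9-dione | CC(C)=CCC[C@]1(C)[C@@H](CC=O)C[C@]2(CC=C(C)C)C(=O)[C@@]1(CC=C(C)C)C(=O)C(C(=O)c1ccc3OC(c4ccccc4)(c4ccccc4)Oc3c1)=C2O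
F5 | step 3 | 6-methylhept-5-en-1-yne | CC(C)=CCCC#C
F6 | step 3 | methyl 7-methyloct-6-en-2-ynoate | CC(C)=CCCC#CC(=O)OC
F7 | step 3 | methyl (2E)-2-iodo-3,7-dimethylocta-2,6-dienoate | COC(=O)/C(I)=C(/C)CCC=C(C)C
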